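**Retrosynthetic overview**

1. Target 19 ⇒ silyl ether 18 ⇒ acyclic nitro keto enoate 16. The only ring is closed last, at C2–C3, by 6-exo conjugate addition of a C3 nitronate to C2 and loss of nitrite (ring carbons: C1 ketone, C2 bearing CH2CO2Me, C3 =CH, C4 carbinol, C5 geranylgeranyl-bearing, C6 CH2).
2. Enabling feature: the 1,4-dicarbonyl array C1(=O)–C2–CH2–CO2Me. C2 is β to the ester (an acceptor in MeO2C–CH=C2H–C1=O) and α to the ring ketone (acidic C2–H for E1cB). C3, the β-carbon of the final enone, is made a donor by a nitro group that leaves as nitrite, so two acceptor carbons are joined by polarity reversal.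
3. 16 ⇒ 2-alkylfuran 13 (the furan is the masked Z-4-oxo-2-enoate, opened with singlet oxygen) ⇒ aldehyde 10 + nitromethane (catalytic asymmetric Henry reaction sets C4).
4. 10 ⇒ Evans alkylation of 3-(furan-2-yl)propanoyl imide 6 with geranylgeranyl bromide 2 (sets C5).

Key step: step 10

Remark: "geranylgeranyl" = (2E,6E,10E)-3,7,11,15-tetramethylhexadeca-2,6,10,14-tetraen-1-yl.
Assumption: the sense of induction of the bis(oxazoline) ligand in step 6 is fixed on a model α-branched aldehyde, and the antipode that attacks the Si face of the aldehyde is used.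

**Step 1**
Reactants: 1 (2E,6E,10E)-geranylgeraniol
Product: 2 (2E,6E,10E)-geranylgeranyl bromide
Conditions: PBr3 (0.4 equiv), Et2O, −10 °C; used crude
Reagents that add atoms: phosphorus tribromide, BrP(Br)Br
Why: Bromination of the primary allylic alcohol with PBr3 at low temperature should give the allylic bromide by SN2-type displacement without allylic transposition or loss of the 2E geometry, and no stereocentre is formed.

**Step 2**
Reactants: 3 3-(furan-2-yl)propanoic acid; 4 (R)-4-benzyloxazolidin-2-one
Product: 6 (R)-4-benzyl-3-[3-(furan-2-yl)propanoyl]oxazolidin-2-one, via mixed pivalic anhydride 5 (not isolated)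
Conditions: PivCl, Et3N, THF, −20 °C; then LiCl, 4, −20 °C to rt
Reagents that add atoms: pivaloyl chloride, CC(C)(C)C(Cl)=O (its acyl group is present only in 5 and is lost again on the way to 6)
Why: N-Acylation of the oxazolidinone through the mixed anhydride (LiCl/Et3N activation) is a standard mild imide formation that should leave the furan untouched.

**Step 3**
Reactants: 6 (R)-4-benzyl-3-[3-(furan-2-yl)propanoyl]oxazolidin-2-one; 2 geranylgeranyl bromide
Product: 8 (R)-4-benzyl-3-[(2R,4E,8E,12E)-2-(furan-2-ylmethyl)-5,9,13,17-tetramethyloctadeca-4,8,12,16-tetraenoyl]oxazolidin-2-one, via sodium Z-enolate 7 (not isolated)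
Conditions: NaN(SiMe3)2, THF, −78 °C; then 2, −78 to −40 °C
Reagents that add atoms: sodium bis(trimethylsilyl)amide, C[Si](C)(C)[N-][Si](C)(C)C.[Na+] (supplies only the sodium of 7)
Why: Evans asymmetric alkylation: the chelated Z-enolate 7 should be attacked by the reactive allylic bromide on the face opposite the benzyl group of the (R)-auxiliary, which sets the (R) centre that becomes C5 of the ring.

**Step 4**
Reactants: 8 the alkylated imide
Product: 9 (2R,4E,8E,12E)-2-(furan-2-ylmethyl)-5,9,13,17-tetramethyloctadeca-4,8,12,16-tetraen-1-ol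
Conditions: LiBH4, Et2O–THF, 0 °C
Reagents that add atoms: none
Why: Reductive cleavage of the imide with LiBH4 should give the primary alcohol and return auxiliary 4, with no enolisation of the stereocentre.

**Step 5**
Reactants: 9 the primary alcohol
Product: 10 (2R,4E,8E,12E)-2-(furan-2-ylmethyl)-5,9,13,17-tetramethyloctadeca-4,8,12,16-tetraenal
Conditions: Dess–Martin periodinane, CH2Cl2, 0 °C to rt; used at once
Reagents that add atoms: none
Why: Dess–Martin oxidation is mild enough to spare the furan and the four trisubstituted alkenes, and the α-branched aldehyde should keep its configuration if it is carried on without storage.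

**Step 6**
Reactants: 10 the aldehyde; 11 nitromethane
Product: 12 (2R,3R,5E,9E,13E)-3-(furan-2-ylmethyl)-6,10,14,18-tetramethyl-1-nitrononadeca-5,9,13,17-tetraen-2-ol
Conditions: Cu(OAc)2·H2O (5 mol%), indane-fused bis(oxazoline) ligand (5.5 mol%, antipode for Si-face attack), MeNO2 in excess, EtOH, 0 °C to rt
Reagents that add atoms: none
Why: Catalytic asymmetric Henry (nitroaldol) addition, in which all atoms of the aldehyde and of one molecule of nitromethane end up in the product: the copper–bis(oxazoline) complex should bind the aldehyde and deliver the nitronate to its Si face, so the new carbinol (later C4) is set (R) by the catalyst, the α-centre with its two similar CH2R arms having almost no bias of its own.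

**Step 7**
Reactants: 12 the nitro alcohol
Product: 13 tert-butyl{[(2R,3R,5E,9E,13E)-3-(furan-2-ylmethyl)-6,10,14,18-tetramethyl-1-nitrononadeca-5,9,13,17-tetraen-2-yl]oxy}dimethylsilane
Conditions: TBSCl, imidazole, DMF, 35 °C
Reagents that add atoms: tert-butyldimethylsilyl chloride, CC(C)(C)[Si](C)(C)Cl
Why: Silylation of the secondary alcohol (imidazole is too weak to form the nitronate) blocks retro-nitroaldol cleavage and later shields the γ-oxygenated enone from base.

**Step 8**
Reactants: 13 the silylated nitro furan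
Product: 15 5-{(2R,3R)-3-[(tert-butyldimethylsilyl)oxy]-2-geranylgeranyl-4-nitrobutyl}-5-hydroxyfuran-2(5H)-one (epimers at the hemiketal carbon), via furan endoperoxide 14 (not isolated)
Conditions: O2, visible light, tetraphenylporphyrin (cat.), i-Pr2NEt, CH2Cl2, −78 °C; then cold aq. NaH2PO4
Reagents that add atoms: dioxygen, O=O
Why: Dye-sensitised photooxygenation: singlet oxygen should add [4+2] to the electron-rich furan much faster than it attacks the trisubstituted alkenes, and the hindered base should open endoperoxide 14 by Kornblum–DeLaMare rearrangement at its single bridgehead C–H to the γ-hydroxybutenolide, the ring form of the Z-4-oxo-2-enoic acid.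

**Step 9**
Reactants: 15 the γ-hydroxybutenolide
Product: 16 methyl (2Z,6R,7R)-7-[(tert-butyldimethylsilyl)oxy]-6-geranylgeranyl-8-nitro-4-oxooct-2-enoate
Conditions: TMSCHN2 (1.2 equiv), MeOH–toluene, 0 °C; AcOH quench
Reagents that add atoms: (trimethylsilyl)diazomethane, C[Si](C)(C)C=[N+]=[N-]
Why: Esterification with (trimethylsilyl)diazomethane should methylate the ring-opened carboxylic acid tautomer under neutral conditions, giving the open-chain keto enoate with no base present that could start the cyclisation early.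

**Step 10**
Reactants: 16 the nitro keto enoate
Product: 18 methyl 2-[(3R,4R)-3-[(tert-butyldimethylsilyl)oxy]-4-geranylgeranyl-6-oxocyclohex-1-en-1-yl]acetate, via cyclised nitro ketone 17 (not isolated)
Conditions: DBU (2.5 equiv), MeCN, 0 °C to rt
Reagents that add atoms: none
Why: DBU should form the nitronate at C3, which adds to C2 of the ene-dicarbonyl in a 6-exo-trig conjugate addition (attack at the other alkene carbon would be 7-endo) to give β-nitro ketone 17, after which the C1 ketone acidifies C2–H and E1cB loss of nitrite leaves the C2=C3 enone. The closest known reaction type is the DBU-mediated conjugate addition of a nitroalkane to an ene-dicarbonyl acceptor followed by elimination of nitrous acid (nitroalkane as alkylidene donor), run here intramolecularly. Two acceptor-type carbons are thereby joined, C3 (β-carbon of the final enone) and C2 (β-carbon of the ester), because the nitro group reverses the polarity of C3 and then leaves without a trace. No stereocentre of the product is created (the transient centres at C2 and C3 of 17 are erased by the elimination), and C4 and C5 are not enolisable in 16 or 17 and should be kept. The step needs regioselectivity in the addition, secured by ring size and by the ester activating C2, and the right direction of elimination, secured by the C1 ketone, which makes the C2 enolate form and nitrite rather than silanolate leave; the silyl ether also prevents retro-nitroaldol opening and base isomerisation of a free γ-hydroxy enone.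

**Step 11**
Reactants: 18 the silyl-protected enone
Product: 19 methyl 2-[(3R,4R)-4-geranylgeranyl-3-hydroxy-6-oxocyclohex-1-en-1-yl]acetate (target)
Conditions: HF·pyridine, pyridine, THF, 0 °C to rt
Reagents that add atoms: none
Why: Buffered fluoride desilylation should free the C4 hydroxyl without epimerising it and without isomerising the γ-hydroxy enone or the polyene chain.

**Compound list**

1 | (2E,6E,10E)-geranylgeraniol | OC/C=C(\C)CC/C=C(\C)CC/C=C(\C)CCC=C(C)C | starting material
2 | (2E,6E,10E)-geranylgeranyl bromide | BrC/C=C(\C)CC/C=C(\C)CC/C=C(\C)CCC=C(C)C | intermediate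
3 | 3-(furan-2-yl)propanoic acid | OC(=O)CCc1ccco1 | starting material
4 | (R)-4-benzyloxazolidin-2-one | O=C1N[C@H](Cc2ccccc2)CO1 | starting material
5 | 3-(furan-2-yl)propanoic pivalic anhydride | CC(C)(C)C(=O)OC(=O)CCc1ccco1 | intermediate
6 | (R)-4-benzyl-3-[3-(furan-2-yl)propanoyl]oxazolidin-2-one | O=C(CCc1ccco1)N1[C@H](Cc2ccccc2)COC1=O | intermediate
7 | sodium (Z)-1-[(R)-4-benzyl-2-oxooxazolidin-3-yl]-3-(furan-2-yl)prop-1-en-1-olate | [Na+].[O-]/C(=C\Cc1ccco1)N1[C@H](Cc2ccccc2)COC1=O | intermediate
8 | (R)-4-benzyl-3-[(2R,4E,8E,12E)-2-(furan-2-ylmethyl)-5,9,13,17-tetramethyloctadeca-4,8,12,16-tetraenoyl]oxazolidin-2-one | O=C([C@H](C/C=C(\C)CC/C=C(\C)CC/C=C(\C)CCC=C(C)C)Cc1ccco1)N1[C@H](Cc2ccccc2)COC1=O | intermediate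
9 | (2R,4E,8E,12E)-2-(furan-2-ylmethyl)-5,9,13,17-tetramethyloctadeca-4,8,12,16-tetraen-1-ol | OC[C@H](C/C=C(\C)CC/C=C(\C)CC/C=C(\C)CCC=C(C)C)Cc1ccco1 | intermediate
10 | (2R,4E,8E,12E)-2-(furan-2-ylmethyl)-5,9,13,17-tetramethyloctadeca-4,8,12,16-tetraenal | O=C[C@H](C/C=C(\C)CC/C=C(\C)CC/C=C(\C)CCC=C(C)C)Cc1ccco1 | intermediate
11 | nitromethane | C[N+](=O)[O-] | starting material
12 | (2R,3R,5E,9E,13E)-3-(furan-2-ylmethyl)-6,10,14,18-tetramethyl-1-nitrononadeca-5,9,13,17-tetraen-2-ol | [O-][N+](=O)C[C@H](O)[C@H](C/C=C(\C)CC/C=C(\C)CC/C=C(\C)CCC=C(C)C)Cc1ccco1 | intermediate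
13 | tert-butyldimethylsilyl ether of 12 | [O-][N+](=O)C[C@H](O[Si](C)(C)C(C)(C)C)[C@H](C/C=C(\C)CC/C=C(\C)CC/C=C(\C)CCC=C(C)C)Cc1ccco1 | intermediate
14 | 1-{(2R,3R)-3-[(tert-butyldimethylsilyl)oxy]-2-geranylgeranyl-4-nitrobutyl}-2,3,7-trioxabicyclo[2.2.1]hept-5-ene (furan endoperoxide, bridgehead centres as formed) | [O-][N+](=O)C[C@H](O[Si](C)(C)C(C)(C)C)[C@H](C/C=C(\C)CC/C=C(\C)CC/C=C(\C)CCC=C(C)C)CC12OOC(C=C1)O2 | intermediate
15 | 5-{(2R,3R)-3-[(tert-butyldimethylsilyl)oxy]-2-geranylgeranyl-4-nitrobutyl}-5-hydroxyfuran-2(5H)-one (hemiketal epimers) | [O-][N+](=O)C[C@H](O[Si](C)(C)C(C)(C)C)[C@H](C/C=C(\C)CC/C=C(\C)CC/C=C(\C)CCC=C(C)C)CC1(O)OC(=O)C=C1 | intermediate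
16 | methyl (2Z,6R,7R)-7-[(tert-butyldimethylsilyl)oxy]-6-geranylgeranyl-8-nitro-4-oxooct-2-enoate | [O-][N+](=O)C[C@H](O[Si](C)(C)C(C)(C)C)[C@H](C/C=C(\C)CC/C=C(\C)CC/C=C(\C)CCC=C(C)C)CC(=O)/C=C\C(=O)OC | intermediate
17 | methyl 2-[(3R,4R)-3-[(tert-butyldimethylsilyl)oxy]-4-geranylgeranyl-2-nitro-6-oxocyclohexyl]acetate (ring C1 and C2 as formed) | COC(=O)CC1C([N+](=O)[O-])[C@H](O[Si](C)(C)C(C)(C)C)[C@H](C/C=C(\C)CC/C=C(\C)CC/C=C(\C)CCC=C(C)C)CC1=O | intermediate
18 | methyl 2-[(3R,4R)-3-[(tert-butyldimethylsilyl)oxy]-4-geranylgeranyl-6-oxocyclohex-1-en-1-yl]acetate | COC(=O)CC1=C[C@H](O[Si](C)(C)C(C)(C)C)[C@H](C/C=C(\C)CC/C=C(\C)CC/C=C(\C)CCC=C(C)C)CC1=O | intermediate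
19 | methyl 2-[(3R,4R)-4-geranylgeranyl-3-hydroxy-6-oxocyclohex-1-en-1-yl]acetate (hydroxyl and geranylgeranyl cis) | COC(=O)CC1=C[C@H](O)[C@H](C/C=C(\C)CC/C=C(\C)CC/C=C(\C)CCC=C(C)C)CC1=O | target

**Step count and risks**

Total: 11 steps. Longest linear sequence: 10 steps (3 to 19 through steps 2–11; equally 1 to 19 through steps 1 and 3–11).

Steps most likely to fail:

1. Step 10 (key step). What may go wrong: conjugate addition of the nitronate at the other alkene carbon (7-endo, the carbon activated by the ketone), or β-elimination of silanolate from the nitronate before ring closure. Fallback: the acceptor is changed to one with a single electrophilic carbon. Setting out from 15, acid-catalysed methanolysis (MeOH, HC(OMe)3, cat. PPTS) should give the 5-methoxybutenolide pseudoester F1, in which only C2 (the β-carbon of the butenolide) can accept a nucleophile. DBU in MeCN should then close the ring there to the bicyclic nitro lactone F2. NaOMe in MeOH should open the lactone to the methyl ester, release the C1 ketone from the ketal and eliminate nitrite, coming back to the route at 18.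

2. Step 8. What may go wrong: ene reaction of singlet oxygen with the four trisubstituted alkenes (allylic hydroperoxides) before the furan is consumed. Fallback: a non-photochemical, electrophilic ring opening. Setting out from 13, NBS with NaHCO3 in aqueous acetone at −15 °C should open the furan to the Z keto enal F3, and pyridine should isomerise it to the E keto enal F4. Pinnick oxidation (NaClO2, NaH2PO4, 2-methyl-2-butene) should give the E keto acid F5, and TMSCHN2 the E keto ester F6. Under the DBU conditions of step 10, F6 should cyclise through 17 and come back to the route at 18.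

3. Step 6. What may go wrong: insufficient facial control by the catalyst at the hindered α-branched aldehyde, giving a mixture of C4 epimers. Fallback: enzymatic differentiation of the epimers instead of catalyst control. Setting out from 10, a nitroaldol reaction without chiral catalyst (nitromethane, cat. KF, i-PrOH) should give 12 together with the (2S) epimer F7. A lipase (Burkholderia cepacia lipase, vinyl acetate, t-BuOMe) should acetylate the (2S) carbinol selectively, since the empirical size rule for secondary alcohols places the branched chain in the large pocket. This gives the (2S) acetate F8, which is removed by chromatography, and the route is rejoined at 12.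

**Further compounds**

F1 | step 10 | 5-{(2R,3R)-3-[(tert-butyldimethylsilyl)oxy]-2-geranylgeranyl-4-nitrobutyl}-5-methoxyfuran-2(5H)-one (ketal epimers) | [O-][N+](=O)C[C@H](O[Si](C)(C)C(C)(C)C)[C@H](C/C=C(\C)CC/C=C(\C)CC/C=C(\C)CCC=C(C)C)CC1(OC)OC(=O)C=C1
F2 | step 10 | (5R,6R)-5-[(tert-butyldimethylsilyl)oxy]-6-geranylgeranyl-7a-methoxy-4-nitrohexahydro-1-benzofuran-2(3H)-one (other centres as formed) | O=C1CC2C([N+](=O)[O-])[C@H](O[Si](C)(C)C(C)(C)C)[C@H](C/C=C(\C)CC/C=C(\C)CC/C=C(\C)CCC=C(C)C)CC2(OC)O1
F3 | step 8 | (2Z,6R,7R)-7-[(tert-butyldimethylsilyl)oxy]-6-geranylgeranyl-8-nitro-4-oxooct-2-enal | [O-][N+](=O)C[C@H](O[Si](C)(C)C(C)(C)C)[C@H](C/C=C(\C)CC/C=C(\C)CC/C=C(\C)CCC=C(C)C)CC(=O)/C=C\C=O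
F4 | step 8 | (2E,6R,7R)-7-[(tert-butyldimethylsilyl)oxy]-6-geranylgeranyl-8-nitro-4-oxooct-2-enal | [O-][N+](=O)C[C@H](O[Si](C)(C)C(C)(C)C)[C@H](C/C=C(\C)CC/C=C(\C)CC/C=C(\C)CCC=C(C)C)CC(=O)/C=C/C=O
F5 | step 8 | (2E,6R,7R)-7-[(tert-butyldimethylsilyl)oxy]-6-geranylgeranyl-8-nitro-4-oxooct-2-enoic acid | [O-][N+](=O)C[C@H](O[Si](C)(C)C(C)(C)C)[C@H](C/C=C(\C)CC/C=C(\C)CC/C=C(\C)CCC=C(C)C)CC(=O)/C=C/C(=O)O
F6 | step 8 | methyl (2E,6R,7R)-7-[(tert-butyldimethylsilyl)oxy]-6-geranylgeranyl-8-nitro-4-oxooct-2-enoate | [O-][N+](=O)C[C@H](O[Si](C)(C)C(C)(C)C)[C@H](C/C=C(\C)CC/C=C(\C)CC/C=C(\C)CCC=C(C)C)CC(=O)/C=C/C(=O)OC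
F7 | step 6 | (2S,3R,5E,9E,13E)-3-(furan-2-ylmethyl)-6,10,14,18-tetramethyl-1-nitrononadeca-5,9,13,17-tetraen-2-ol | [O-][N+](=O)C[C@@H](O)[C@H](C/C=C(\C)CC/C=C(\C)CC/C=C(\C)CCC=C(C)C)Cc1ccco1
F8 | step 6 | (2S,3R,5E,9E,13E)-3-(furan-2-ylmethyl)-6,10,14,18-tetramethyl-1-nitrononadeca-5,9,13,17-tetraen-2-yl acetate | [O-][N+](=O)C[C@@H](OC(C)=O)[C@H](C/C=C(\C)CC/C=C(\C)CC/C=C(\C)CCC=C(C)C)Cc1ccco1
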